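**Retrosynthetic overview**

- Feature: the quaternary C-8 of the chromenedione (chromene numbering; side chain C-1', C-2') carries CH2–CH=CMe2 and CH2–C-2'H–C(CH3)=CH2. With both C=C bonds read as carbonyls, prenyl C-2, prenyl C-1, C-8, C-1', C-2' and the isopropenyl carbon form a 1,6-keto aldehyde, that is, a cleaved cyclohex-3-ene spiro-fused to ring A at C-8.
- Key disconnection: C-8–CH2(prenyl) and C-1'–C-2' by an enantioselective spiro-Diels–Alder reaction of 3-methylene-6-methylpyran-2,4-dione (all six carbons of ring A) with the trienoate diene. A Me3Si group is placed on the future isopropenyl methyl, because in a plain 3-methyl-4-alkyl diene the two termini are electronically opposed, whereas the allylsilane forces C-2' onto the exocyclic CH2. Silicon is lost after ozonolysis.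
- Later disconnections: prenyl and isopropenyl C=C (Wittig, methylenation), the acyl C–C bond at the pyranone methyl, C-6–C-7 (lactone-to-carbocycle Claisen), and the pyran ring (Knoevenagel/oxa-6π with 3-methylbut-2-enal).
- Ring order: spiro cyclohexene (scaffold, later cleaved), then the ring A carbocycle, then the 2,2-dimethylpyran ring. C-8 and C-2' come from the cycloaddition, the acyl stereocentre from (R)-2-methylbutanoic acid.

Key step: step 6

Remark: the absolute sense of induction in step 6 is not assigned in advance; the oxazaborolidine enantiomer is chosen to deliver adduct 11.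

**Route**

Step 1
Reactants: 1 isoprene (2-methylbuta-1,3-diene)
Product: 2 2-[(trimethylsilyl)methyl]buta-1,3-diene
Conditions: lithium 2,2,6,6-tetramethylpiperidide, KOt-Bu, THF, −78 °C; then Me3SiCl, −78 °C to rt
Reagents that add atoms: chlorotrimethylsilane, C[Si](C)(C)Cl
Why: Allylic metalation of the isoprene methyl group by the mixed lithium/potassium amide base gives the cross-conjugated isoprenyl potassium, which should be silylated on its CH2 carbon (metalation–silylation).

Step 2
Reactants: 2 2-[(trimethylsilyl)methyl]buta-1,3-diene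
Product: 3 3-[(trimethylsilyl)methyl]-2,5-dihydrothiophene 1,1-dioxide
Conditions: SO2 (liquid, excess), hydroquinone (cat.), sealed tube, rt
Reagents that add atoms: sulfur dioxide, O=S=O
Why: Cheletropic [4+1] addition of SO2 to the s-cis diene should give the 3-sulfolene, a masked diene that can be alkylated next to sulfur.

Step 3
Reactants: 3 3-[(trimethylsilyl)methyl]-2,5-dihydrothiophene 1,1-dioxide; 4 methyl (2E)-4-bromo-2-methylbut-2-enoate
Product: 5 methyl (2E)-4-{1,1-dioxo-3-[(trimethylsilyl)methyl]-2,5-dihydrothiophen-2-yl}-2-methylbut-2-enoate (racemic)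
Conditions: LiN(SiMe3)2 (added last to 3 + 4), THF/HMPA, −78 °C
Reagents that add atoms: none
Why: The α-sulfonyl allyl anion, trapped in situ before it can ring-open, should undergo SN2 alkylation by the primary allylic bromide at C-2 (next to the substituted alkene carbon), the regiochemistry known for 3-alkyl-3-sulfolenes.

Step 4
Reactants: 5 methyl (2E)-4-{1,1-dioxo-3-[(trimethylsilyl)methyl]-2,5-dihydrothiophen-2-yl}-2-methylbut-2-enoate
Product: 6 methyl (2E,5Z)-2-methyl-6-[(trimethylsilyl)methyl]octa-2,5,7-trienoate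
Conditions: toluene, NaHCO3 (0.2 equiv), N2 sweep, 110 °C
Reagents that add atoms: none
Why: Disrotatory retro-cheletropic loss of SO2 turns the C-2 substituent outward, so the ester chain should end trans to the vinyl group (5Z by CIP, the shape of an (E)-3-methyl-1,3-diene).

Step 5
Reactants: 7 4-hydroxy-3,6-dimethyl-2H-pyran-2-one
Product: 8 3,6-dimethyl-3-(phenylselanyl)-2H-pyran-2,4(3H)-dione (racemic)
Conditions: PhSeCl, pyridine, CH2Cl2, 0 °C
Reagents that add atoms: benzeneselenenyl chloride, Cl[Se]c1ccccc1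
Why: Electrophilic α-selenenylation of the cyclic 1,3-dicarbonyl enol at C-3 should give the quaternary selenide, whose only β-hydrogens are those of the 3-methyl group.

Step 6
Reactants: 8 3,6-dimethyl-3-(phenylselanyl)-2H-pyran-2,4(3H)-dione; 6 methyl (2E,5Z)-2-methyl-6-[(trimethylsilyl)methyl]octa-2,5,7-trienoate
Product: 11 methyl (2E)-2-methyl-4-{(6S,10R)-3-methyl-1,5-dioxo-9-[(trimethylsilyl)methyl]-2-oxaspiro[5.5]undeca-3,8-dien-10-yl}but-2-enoate, via selenoxide 9 (not isolated), via 3-methylene-6-methylpyran-2,4-dione 10 (not isolated)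
Conditions: 8, O3, CH2Cl2, −78 °C; Ar purge, −45 °C; then cannula into 6, 1-(2-methylphenyl)-3,3-diphenyltetrahydro-1H,3H-pyrrolo[1,2-c][1,3,2]oxazaborole·Tf2NH (20 mol %, as the single enantiomer giving (6S,10R)-11, oxazaborolidine in slight excess over the acid), 4 Å MS, CH2Cl2, −78 °C
Reagents that add atoms: none
Why: Proposed new method: low-temperature selenoxide syn-elimination should release the methylene dione 10 free of amine, and the cationic oxazaborolidine, bound to the more basic C-4 (vinylogous ester) carbonyl, should make it the 2π partner of a concerted but strongly asynchronous [4+2] cycloaddition in which the diene carbon γ to silicon bonds first to the exocyclic CH2 (β-silyl stabilisation of the developing allyl cation) and the unsubstituted terminus then closes onto C-3. The closest known reactions are the spiroannulation of in situ 2-methylene-1,3-diones with 1,3-dienes, the Lewis-acid-catalysed para-selective Diels–Alder reactions of 2-(silylmethyl)buta-1,3-dienes, and the enantioselective Diels–Alder reactions of α-substituted enones and quinones under cationic oxazaborolidine catalysis. The spiro cyclohexene is closed by this intermolecular [4+2] mode, both new σ bonds (C-8–CH2 of the later prenyl group and C-1'–C-2') forming suprafacially on each component. C-2' follows from the 5Z geometry, which holds the ester chain outside, together with the diene face left open by the catalyst, and the spiro carbon (later C-8) follows from endo placement of the boron-activated C-4 carbonyl, which puts the chain cis to that ketone. The step needs regio-, endo- and facial selectivity and must outrun hetero-Diels–Alder addition through the enone oxygen: the allylsilane secures the first, secondary overlap with the coordinated carbonyl the second, the aryl shield of the catalyst (its oxygen contacting the vinylic C-5–H as in quinone complexes) the third, and boron coordination of the C-4 oxygen at −78 °C the last.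

Step 7
Reactants: 11 methyl (2E)-2-methyl-4-{(6S,10R)-3-methyl-1,5-dioxo-9-[(trimethylsilyl)methyl]-2-oxaspiro[5.5]undeca-3,8-dien-10-yl}but-2-enoate
Product: 13 methyl (2E)-5-acetyl-2-methyl-6-[6-methyl-2,4-dioxo-3-(2-oxoethyl)-3,4-dihydro-2H-pyran-3-yl]hex-2-enoate (both stereocentres as in 11), via α-silyl ketone 12 (not isolated)
Conditions: O3, CH2Cl2, −78 °C (Sudan Red 7B end point); Me2S, −78 °C to rt; then 0.5 M HCl, THF, 0 °C
Reagents that add atoms: ozone, [O-][O+]=O
Why: Ozonolysis should cleave the electron-rich ring allylsilane alkene in preference to the enoate and the push–pull pyranone alkene, and mild acid should protodesilylate the α-silyl ketone 12 to the methyl ketone without base, so C-2' is not epimerised.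

Step 8
Reactants: 13 methyl (2E)-5-acetyl-2-methyl-6-[6-methyl-2,4-dioxo-3-(2-oxoethyl)-3,4-dihydro-2H-pyran-3-yl]hex-2-enoate
Product: 14 methyl (2E)-5-acetyl-2-methyl-6-[6-methyl-3-(3-methylbut-2-en-1-yl)-2,4-dioxo-3,4-dihydro-2H-pyran-3-yl]hex-2-enoate (stereocentres as in 11)
Conditions: i-PrPPh3I, KN(SiMe3)2, THF, 0 °C; ylide (1.05 equiv) added slowly to 13, THF, −78 to −30 °C
Reagents that add atoms: isopropyltriphenylphosphonium iodide, CC(C)[P+](c1ccccc1)(c1ccccc1)c1ccccc1.[I-]
Why: Wittig olefination: at −78 °C the unstabilised ylide should react with the aldehyde far faster than with the methyl ketone, the vinylogous ester carbonyl or the ester groups, giving the prenyl group.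

Step 9
Reactants: 14 methyl (2E)-5-acetyl-2-methyl-6-[6-methyl-3-(3-methylbut-2-en-1-yl)-2,4-dioxo-3,4-dihydro-2H-pyran-3-yl]hex-2-enoate
Product: 15 methyl (2E)-2,6-dimethyl-5-{[6-methyl-3-(3-methylbut-2-en-1-yl)-2,4-dioxo-3,4-dihydro-2H-pyran-3-yl]methyl}hepta-2,6-dienoate (stereocentres as in 11)
Conditions: Zn, CH2Br2, TiCl4, THF, 0 °C (aged reagent); then 14, CH2Cl2, rt
Reagents that add atoms: dibromomethane, BrCBr
Why: Takai–Lombardo methylenation is non-basic and selective for ketones over esters and lactones, so the methyl ketone should become the isopropenyl group with the adjacent C-2' intact.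

Step 10
Reactants: 16 (R)-2-methylbutanoic acid
Product: 17 (2R)-N-methoxy-N,2-dimethylbutanamide
Conditions: 1,1'-carbonyldiimidazole, CH2Cl2, rt; then MeNHOMe·HCl, rt
Reagents that add atoms: N,O-dimethylhydroxylamine hydrochloride, CNOC.Cl
Why: Amidation through the acyl imidazole should give the Weinreb amide without a base strong enough to enolise the α-stereocentre.

Step 11
Reactants: 15 methyl (2E)-2,6-dimethyl-5-{[6-methyl-3-(3-methylbut-2-en-1-yl)-2,4-dioxo-3,4-dihydro-2H-pyran-3-yl]methyl}hepta-2,6-dienoate; 17 (2R)-N-methoxy-N,2-dimethylbutanamide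
Product: 18 methyl (2E)-2,6-dimethyl-5-{[3-(3-methylbut-2-en-1-yl)-6-[(3R)-3-methyl-2-oxopentyl]-2,4-dioxo-3,4-dihydro-2H-pyran-3-yl]methyl}hepta-2,6-dienoate (ring and chain stereocentres as in 11)
Conditions: LiN(SiMe3)2 (1.2 equiv), THF, −78 °C; then 17, −78 to −20 °C; aq. NH4Cl
Reagents that add atoms: none
Why: The 6-methyl group is a vinylogous methyl ketone and the most acidic C–H; its lithium dienolate should react at the γ-carbon, as vinylogous ester dienolates do, with the Weinreb amide, whose chelated tetrahedral adduct stops over-addition and protects the (R)-α-centre (Claisen-type C-acylation).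

Step 12
Reactants: 18 methyl (2E)-2,6-dimethyl-5-{[3-(3-methylbut-2-en-1-yl)-6-[(3R)-3-methyl-2-oxopentyl]-2,4-dioxo-3,4-dihydro-2H-pyran-3-yl]methyl}hepta-2,6-dienoate
Product: 20 methyl (2E,5R)-5-{[(1S)-2,6-dihydroxy-3-[(2R)-2-methylbutanoyl]-1-(3-methylbut-2-en-1-yl)-4-oxocyclohexa-2,5-dien-1-yl]methyl}-2,6-dimethylhepta-2,6-dienoate (enol form of the 2-acylcyclohexane-1,3,5-trione), via triketo ester 19 (not isolated)
Conditions: NaOMe (3 equiv), MeOH, 0 to 50 °C; then 1 M HCl to pH 3, 0 °C
Reagents that add atoms: none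
Why: Methoxide should open the enol lactone to the 3,5,7-triketo ester 19, whose doubly activated C-6 methylene attacks the ester carbon in a 6-exo-trig Dieckmann (Claisen) closure driven by the β-triketone anion; the quaternary centre cannot epimerise and the acyl α-centre is shielded because more acidic positions are deprotonated first.

Step 13
Reactants: 20 methyl (2E,5R)-5-{[(1S)-2,6-dihydroxy-3-[(2R)-2-methylbutanoyl]-1-(3-methylbut-2-en-1-yl)-4-oxocyclohexa-2,5-dien-1-yl]methyl}-2,6-dimethylhepta-2,6-dienoate; 21 3-methylbut-2-enal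
Product: 23 methyl (2E,5R)-5-{[(8R)-7-hydroxy-2,2-dimethyl-6-[(2R)-2-methylbutanoyl]-8-(3-methylbut-2-en-1-yl)-5-oxo-5,8-dihydro-2H-chromen-8-yl]methyl}-2,6-dimethylhepta-2,6-dienoate, via oxatriene 22 (not isolated)
Conditions: ethylenediammonium diacetate (20 mol %), toluene, 70 °C
Reagents that add atoms: none
Why: Knoevenagel condensation at C-4a (the only enolic C–H) gives the 1-oxatriene 22, which closes by reversible oxa-6π electrocyclisation; closure through O-8a keeps the acyl group flanked by the chelated 5-oxo/7-hydroxy pair and should be the thermodynamic outcome, and no stereocentre is formed (C-2 is gem-dimethyl).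

Step 14
Reactants: 23 methyl (2E,5R)-5-{[(8R)-7-hydroxy-2,2-dimethyl-6-[(2R)-2-methylbutanoyl]-8-(3-methylbut-2-en-1-yl)-5-oxo-5,8-dihydro-2H-chromen-8-yl]methyl}-2,6-dimethylhepta-2,6-dienoate
Product: 24 (2E,5R)-5-{[(8R)-7-hydroxy-2,2-dimethyl-6-[(2R)-2-methylbutanoyl]-8-(3-methylbut-2-en-1-yl)-5-oxo-5,8-dihydro-2H-chromen-8-yl]methyl}-2,6-dimethylhepta-2,6-dienoic acid (target)
Conditions: LiOH, THF/MeOH/H2O, 40 °C; then 1 M HCl to pH 3–4, 0 °C
Reagents that add atoms: lithium hydroxide, [Li+].[OH-]
Why: Saponification of the α-methyl enoate should proceed while ring A sits as its unreactive enolate; C-8 is quaternary, C-2' is not activated and the acyl α-centre is shielded by the enolate.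

**Compound list**

1 | isoprene | C=CC(C)=C | starting material
2 | 2-[(trimethylsilyl)methyl]buta-1,3-diene | C=CC(=C)C[Si](C)(C)C | intermediate
3 | 3-[(trimethylsilyl)methyl]-2,5-dihydrothiophene 1,1-dioxide | C[Si](C)(C)CC1=CCS(=O)(=O)C1 | intermediate
4 | methyl (2E)-4-bromo-2-methylbut-2-enoate | BrC/C=C(\C)C(=O)OC | starting material
5 | methyl (2E)-4-{1,1-dioxo-3-[(trimethylsilyl)methyl]-2,5-dihydrothiophen-2-yl}-2-methylbut-2-enoate (racemic) | COC(=O)/C(C)=C/CC1C(C[Si](C)(C)C)=CCS1(=O)=O | intermediate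
6 | methyl (2E,5Z)-2-methyl-6-[(trimethylsilyl)methyl]octa-2,5,7-trienoate | C=C/C(C[Si](C)(C)C)=C/C/C=C(\C)C(=O)OC | intermediate
7 | 4-hydroxy-3,6-dimethyl-2H-pyran-2-one | CC1=CC(O)=C(C)C(=O)O1 | starting material
8 | 3,6-dimethyl-3-(phenylselanyl)-2H-pyran-2,4(3H)-dione (racemic) | CC1=CC(=O)C(C)([Se]c2ccccc2)C(=O)O1 | intermediate
9 | 3,6-dimethyl-3-(phenylseleninyl)-2H-pyran-2,4(3H)-dione (selenoxide) | CC1=CC(=O)C(C)([Se](=O)c2ccccc2)C(=O)O1 | intermediate
10 | 3-methylene-6-methyl-2H-pyran-2,4(3H)-dione | C=C1C(=O)C=C(C)OC1=O | intermediate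
11 | methyl (2E)-2-methyl-4-{(6S,10R)-3-methyl-1,5-dioxo-9-[(trimethylsilyl)methyl]-2-oxaspiro[5.5]undeca-3,8-dien-10-yl}but-2-enoate | C[Si](C)(C)CC1=CC[C@]2(C[C@H]1C/C=C(\C)C(=O)OC)C(=O)C=C(C)OC2=O | intermediate
12 | methyl (2E)-2-methyl-6-[6-methyl-2,4-dioxo-3-(2-oxoethyl)-3,4-dihydro-2H-pyran-3-yl]-5-[(trimethylsilyl)acetyl]hex-2-enoate | O=CC[C@]1(C[C@H](C(=O)C[Si](C)(C)C)C/C=C(\C)C(=O)OC)C(=O)C=C(C)OC1=O | intermediate
13 | methyl (2E)-5-acetyl-2-methyl-6-[6-methyl-2,4-dioxo-3-(2-oxoethyl)-3,4-dihydro-2H-pyran-3-yl]hex-2-enoate | O=CC[C@]1(C[C@H](C(C)=O)C/C=C(\C)C(=O)OC)C(=O)C=C(C)OC1=O | intermediate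
14 | methyl (2E)-5-acetyl-2-methyl-6-[6-methyl-3-(3-methylbut-2-en-1-yl)-2,4-dioxo-3,4-dihydro-2H-pyran-3-yl]hex-2-enoate | CC(C)=CC[C@]1(C[C@H](C(C)=O)C/C=C(\C)C(=O)OC)C(=O)C=C(C)OC1=O | intermediate
15 | methyl (2E)-2,6-dimethyl-5-{[6-methyl-3-(3-methylbut-2-en-1-yl)-2,4-dioxo-3,4-dihydro-2H-pyran-3-yl]methyl}hepta-2,6-dienoate | CC(C)=CC[C@]1(C[C@H](C(C)=C)C/C=C(\C)C(=O)OC)C(=O)C=C(C)OC1=O | intermediate
16 | (R)-2-methylbutanoic acid | CC[C@@H](C)C(=O)O | starting material
17 | (2R)-N-methoxy-N,2-dimethylbutanamide | CC[C@@H](C)C(=O)N(C)OC | intermediate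
18 | methyl (2E)-2,6-dimethyl-5-{[3-(3-methylbut-2-en-1-yl)-6-[(3R)-3-methyl-2-oxopentyl]-2,4-dioxo-3,4-dihydro-2H-pyran-3-yl]methyl}hepta-2,6-dienoate | CC(C)=CC[C@]1(C[C@H](C(C)=C)C/C=C(\C)C(=O)OC)C(=O)C=C(CC(=O)[C@H](C)CC)OC1=O | intermediate
19 | methyl (8R)-2-[(4E)-6-methoxy-5-methyl-6-oxo-2-(prop-1-en-2-yl)hex-4-en-1-yl]-8-methyl-2-(3-methylbut-2-en-1-yl)-3,5,7-trioxodecanoate (other stereocentres as in 18) | CC(C)=CC[C@](C(=O)OC)(C[C@H](C(C)=C)C/C=C(\C)C(=O)OC)C(=O)CC(=O)CC(=O)[C@H](C)CC | intermediate
20 | methyl (2E,5R)-5-{[(1S)-2,6-dihydroxy-3-[(2R)-2-methylbutanoyl]-1-(3-methylbut-2-en-1-yl)-4-oxocyclohexa-2,5-dien-1-yl]methyl}-2,6-dimethylhepta-2,6-dienoate | C=C(C)[C@H](C/C=C(\C)C(=O)OC)C[C@]1(CC=C(C)C)C(O)=C(C(=O)[C@H](C)CC)C(=O)C=C1O | intermediate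
21 | 3-methylbut-2-enal | CC(C)=CC=O | starting material
22 | methyl (2E)-5-{[2-hydroxy-3-[(2R)-2-methylbutanoyl]-5-(3-methylbut-2-en-1-ylidene)-1-(3-methylbut-2-en-1-yl)-4,6-dioxocyclohex-2-en-1-yl]methyl}-2,6-dimethylhepta-2,6-dienoate (stereocentres as in 20) | C=C(C)[C@H](C/C=C(\C)C(=O)OC)C[C@]1(CC=C(C)C)C(O)=C(C(=O)[C@H](C)CC)C(=O)C(=CC=C(C)C)C1=O | intermediate
23 | methyl (2E,5R)-5-{[(8R)-7-hydroxy-2,2-dimethyl-6-[(2R)-2-methylbutanoyl]-8-(3-methylbut-2-en-1-yl)-5-oxo-5,8-dihydro-2H-chromen-8-yl]methyl}-2,6-dimethylhepta-2,6-dienoate | C=C(C)[C@H](C/C=C(\C)C(=O)OC)C[C@]1(CC=C(C)C)C(O)=C(C(=O)[C@H](C)CC)C(=O)C2=C1OC(C)(C)C=C2 | intermediate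
24 | (2E,5R)-5-{[(8R)-7-hydroxy-2,2-dimethyl-6-[(2R)-2-methylbutanoyl]-8-(3-methylbut-2-en-1-yl)-5-oxo-5,8-dihydro-2H-chromen-8-yl]methyl}-2,6-dimethylhepta-2,6-dienoic acid | C=C(C)[C@H](C/C=C(\C)C(=O)O)C[C@]1(CC=C(C)C)C(O)=C(C(=O)[C@H](C)CC)C(=O)C2=C1OC(C)(C)C=C2 | target

**Totals**

Total step count: 14. Longest linear sequence: 12 steps (steps 1–4, 6–9, 11–14, from isoprene).

**Steps most likely to fail**

Step 6 (proposed new method). What may go wrong: insufficient discrimination of the dienophile face or of ketone-endo against lactone-endo approach, diversion into hetero-Diels–Alder addition or desilylative allylation, and deactivation of the boron catalyst by the selenenic acid released with the dienophile. Fallback (known chemistry): setting out from 8 and 6, 8 is oxidised with H2O2 in CH2Cl2/pyridine at 0 °C to rt in the presence of 6 and no Lewis acid. The transient methylene dione then undergoes the thermal spiro-Diels–Alder reaction that such diones show with 2-substituted dienes, its orientation still fixed by the silylmethyl group. This gives the racemic adduct F1 together with its spiro epimer, which is removed by chromatography. F1 is resolved by preparative HPLC on a chiral stationary phase, and the route is rejoined at 11.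

Step 11. What may go wrong: attack of the amide base or of the dienolate on the enol-lactone carbonyl, sluggish acyl transfer from the amide to a stabilised dienolate, or acylation at the α-carbon instead of the γ-carbon. Fallback: setting out from 15 and 17, the amide 17 is reduced with i-Bu2AlH at −78 °C to (R)-2-methylbutanal F2, which is used at once. The lithium dienolate of 15 (LiN(SiMe3)2, −78 °C) adds to this more reactive electrophile at its γ-carbon to give the β-hydroxy ketone F3 (carbinol epimers, of no consequence). Dess–Martin periodinane oxidation then gives 18, where the route is rejoined.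

Step 13. What may go wrong: electrocyclic ring closure through O-5 instead of O-8a, giving the regioisomeric pyran under equilibrating conditions. Fallback: setting out from 20, its dianion is O-alkylated with 3-chloro-3-methylbut-1-yne (DBU, CuCl2 cat., MeCN, 0 °C) at the oxygen deprotonated last, the non-chelated O-8a, to give the 1,1-dimethylpropargyl ether F4. Ph3PAuNTf2-catalysed 6-endo cycloisomerisation (C-4a onto the alkyne, CH2Cl2, rt) then closes the pyran with the ether oxygen fixed in place, giving 23, where the route is rejoined.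

**Further compounds**

F1 | step 6 | methyl (2E)-2-methyl-4-{(6S*,10R*)-3-methyl-1,5-dioxo-9-[(trimethylsilyl)methyl]-2-oxaspiro[5.5]undeca-3,8-dien-10-yl}but-2-enoate (racemate) | C[Si](C)(C)CC1=CCC2(CC1C/C=C(\C)C(=O)OC)C(=O)C=C(C)OC2=O
F2 | step 11 | (R)-2-methylbutanal | CC[C@@H](C)C=O
F3 | step 11 | methyl (2E)-5-{[6-[(3R)-2-hydroxy-3-methylpentyl]-3-(3-methylbut-2-en-1-yl)-2,4-dioxo-3,4-dihydro-2H-pyran-3-yl]methyl}-2,6-dimethylhepta-2,6-dienoate (carbinol epimers) | CC(C)=CC[C@]1(C[C@H](C(C)=C)C/C=C(\C)C(=O)OC)C(=O)C=C(CC(O)[C@H](C)CC)OC1=O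
F4 | step 13 | methyl (2E,5R)-5-{[2-hydroxy-3-[(2R)-2-methylbutanoyl]-1-(3-methylbut-2-en-1-yl)-6-[(2-methylbut-3-yn-2-yl)oxy]-4-oxocyclohexa-2,5-dien-1-yl]methyl}-2,6-dimethylhepta-2,6-dienoate | C=C(C)[C@H](C/C=C(\C)C(=O)OC)C[C@]1(CC=C(C)C)C(O)=C(C(=O)[C@H](C)CC)C(=O)C=C1OC(C)(C)C#C
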